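The runs were generated by integration on assumed constants; the scatter is artificial.

Percent of the charge per day is the unit in which two chemists dispute Thursday's flask, which is the flask asked about, followed to the end of its feed and now left to run on.

| setting | Thursday's | flask |
|---|---|---|
| substrate | 20 mM (fed, over 10 d) | 20 mM (fed, over 10 d) |
| free catalyst | 0.20 mM | 0.20 mM |
| remark | the very flask that is asked about, followed so far; the fed solution adds 1.0 times the starting volume | the fed solution adds 1.0 times the starting volume |
| time |  | 25 d |

Thursday's run (percent of the substrate charged)

| time / d | substrate / % | catalyst intermediate A / % | over-reaction product B / % | catalyst intermediate B / % | target / % |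
|---|---|---|---|---|---|
| 0.500 | 4.0 | 0 | 0.6 | 0 | 1.0 |
| 1.67 | 16.8 | 1.8 | 0 | 0 | 3.0 |
| 3.00 | 24.0 | 1.2 | 0 | 0.6 | 5.4 |
| 4.00 | 27.1 | 0 | 0 | 0.3 | 11.8 |
| 6.00 | 41.1 | 1.7 | 1.8 | 0 | 18.9 |
| 8.00 | 49.7 | 0 | 1.7 | 0.7 | 28.1 |
| 10.0 | 62.7 | 1.3 | 2.0 | 0.4 | 37.0 |

(readings scatter by 1 percentage point)

- every charge counts on the volume at the start, and the solution that is fed holds the whole dose
- percentages count the whole charge, also what has not yet gone in

1. the largest share of what was charged as substrate, at 25 d belongs to (catalyst intermediate A / catalyst intermediate B / target / over-reaction product B / substrate)
2. the largest share itself, whichever of these holds it, in percent of the substrate charged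

The first chemist, who made the forecast, reads a straight line in the target and argues “Fifteen more days at 4.5 per day would consume about 67 points”; easing that for some dependence on concentration, he forecasts target at 86%.

The second, reckoning for herself, notes that the line ran while the feed raised the substrate from 27.1% to 62.7%, and that the feed has now ended. She defines k′, a pseudo-first-order constant, as the fraction of the substrate present that becomes target per day at the final volume. It is the target's daily gain from 6.00 d to 10.0 d over the substrate reading at 8.00 d, times 0.900 for the further thinning of the catalyst, and it reads 0.0819 /d. So the substrate half-life τ is 8.46 d, the time in which k′ halves the substrate present. The 15.0 d after the feed are fewer than two half-lives, so she expects 18.3% of substrate left. She lets over-reaction product B follow the standing target, 3 times as fast on average, up to 11.0%, which, setting aside the 1.00% of the charge that the catalyst can hold at most, leaves target at 70.7%, less than the forecast.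

The flask gives target at 69.2%, with substrate at 21.2%.

    target → over-reaction product A (k = 2.90 × 10⁻⁹ /s)
    catalyst intermediate B ⇌ free catalyst + target (K = 0.00730 M, k = 9.60 × 10⁻⁴ /s)
    substrate + free catalyst ⇌ catalyst intermediate A (K = 17.0 /M, k = 4.00 /M/s)
    catalyst intermediate A → catalyst intermediate B (k = 9.20 × 10⁻⁴ /s)
    free catalyst + target → free catalyst + over-reaction product B (k = 0.00180 /M/s)

The first chemist's straight line has its region up to the end of the feed and just past it, where target goes from 36.4% after 10.0 d to 46.1% after 12.5 d, but over the 15.0 d after the feed the substrate loses 40 percentage points, not his 67 points. Over those days the substrate's own half-life comes to 9.80 d, longer than τ, while free catalyst went from 58.8% to 49.6% of the catalyst charged. In the neighbour flask with 0.050 mM of free catalyst, taking k′ in proportion to the charge stretches τ to 33.8 d, and feeding against that decay gives 66.5% of substrate left; that flask holds 62.7%, more substrate than target, which stands at 36.0%.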